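**Retrosynthetic overview**
1. Feature (germacrane numbering): in the ten-membered carbocycle C1–C10, trans-fused at C6/C7 to the γ-lactone O6–C12(=O)–C11–C7–C6, C4 is the methyl-bearing sp2 carbon of the E C4=C5 alkene and C3 is a plain CH2 two carbons from the Z C10=C1 alkene. The ring is therefore cut at C3–C4 into an E alkenyl iodide (C4) and an alkylborane (C3) grown from a terminal Z diene C10=C1–C2=C3.
2. Ring order: the γ-lactone is made first on a C5–C9 chain, the ten-membered ring second by 9-BBN hydroboration and intramolecular B-alkyl Suzuki–Miyaura coupling. The C11=C13 methylene is unmasked afterwards by selenoxide elimination and the O8 epoxy ester is attached last.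
3. C6–C8 are C2–C4 of D-arabinose. C7 becomes quaternary when the enolate of tert-butyl propionate adds to the furanos-3-ulose anti to the 1,2-acetonide. Sugar C1 becomes C5≡C4–CH3 and then the E iodide; sugar C5 becomes the C9 aldehyde.
4. C9–C10 and the Z diene come from Felkin–Anh addition of (E)-penta-2,4-dien-2-yllithium (from but-2-yn-1-ol). The acyl group is the (2S,3R)-epoxy acid made from tiglic acid by Sharpless epoxidation.

Key step: step 19

Remark: germacrane numbering is used throughout (arabinose C1–C5 = C5–C9); C11 forms as an epimer mixture and is carried without assignment because step 21 removes it; O8 is carried as a 2-naphthylmethyl (NAP) ether instead of a p-methoxybenzyl ether, because it must outlast the trifluoroacetic acid lactonisation of step 9, and it is removed by DDQ in the same way.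

**Route**

Step 1
Reactants: 1 D-arabinose
Product: 2 5-O-(tert-butyldiphenylsilyl)-D-arabinofuranose (anomer mixture)
Conditions: t-BuPh2SiCl, imidazole, DMF, 0 °C to rt
Reagents that add atoms: tert-butyl(chloro)diphenylsilane, CC(C)(C)[Si](Cl)(c1ccccc1)c1ccccc1
Why: Silyl ether formation: the bulky chlorosilane reacts only at the primary hydroxyl, which is free in the furanose but not in the pyranose tautomer, so silylation drains the mutarotation equilibrium into the 5-O-silyl furanose without touching a stereocentre.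

Step 2
Reactants: 2 5-O-TBDPS-D-arabinofuranose
Product: 3 5-O-TBDPS-1,2-O-isopropylidene-β-D-arabinofuranose
Conditions: 2,2-dimethoxypropane, CSA (cat.), acetone, rt
Reagents that add atoms: 2,2-dimethoxypropane, COC(C)(C)OC
Why: Acetalisation (acetonide formation): only the cis O1/O2 pair of the β-furanose can close a dioxolane (O2/O3 are trans), which fixes the β-anomer and leaves 3-OH as the only free hydroxyl.

Step 3
Reactants: 3 5-O-TBDPS-1,2-O-isopropylidene-β-D-arabinofuranose
Product: 4 5-O-TBDPS-1,2-O-isopropylidene-β-D-threo-pentofuranos-3-ulose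
Conditions: Dess–Martin periodinane, CH2Cl2, rt
Reagents that add atoms: none
Why: Dess–Martin oxidation of the single secondary alcohol under non-basic conditions, which avoids epimerisation at C2 and C4 of the ulose.

Step 4
Reactants: 4 furanos-3-ulose; 5 tert-butyl propionate
Product: 7 tert-butyl 2-[5-O-TBDPS-1,2-O-isopropylidene-β-D-lyxofuranos-3-C-yl]propanoate (3-OH free; both epimers at the propanoate carbon), via lithium enolate of tert-butyl propionate 6 (not isolated)
Conditions: 5, LiN(iPr)2, THF, −78 °C; then 4, −78 °C; AcOH quench at −78 °C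
Reagents that add atoms: none
Why: Aldol addition of an ester lithium enolate to a ketone: the enolate attacks from the α face, opposite the cis-fused 1,2-dioxolane and the C4 side chain, so the new tertiary hydroxyl (O7) is cis to O2 (O6) and the carbon branch (C11) trans, which sets C7; the C11 centre is not controlled and not needed.

Step 5
Reactants: 7 aldol adduct
Product: 8 tert-butyl 2-[5-O-TBDPS-2,3-O-isopropylidene-D-lyxofuranos-3-C-yl]propanoate (lactol, anomer mixture)
Conditions: CSA (cat.), acetone, rt
Reagents that add atoms: none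
Why: Acid-catalysed acetal equilibration (acetonide migration): lyxo-configured furanoses settle as 2,3-O-isopropylidene derivatives with a free anomeric hydroxyl, as in the acetonation of lyxose and mannose, because this relieves the all-cis crowding of the 1,2-acetonide; the move frees C1 as a lactol and ties O6/O7 together, which also blocks retro-aldol cleavage in the basic steps that follow.

Step 6
Reactants: 8 2,3-O-isopropylidene lactol
Product: 9 alkynol (terminal C4≡C5 alkyne; O6/O7 acetonide; free 8-OH; 9-OTBDPS; C7-bound CH(CH3)CO2tBu)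
Conditions: dimethyl (1-diazo-2-oxopropyl)phosphonate, K2CO3, MeOH, 0 °C to rt
Reagents that add atoms: dimethyl (1-diazo-2-oxopropyl)phosphonate, COP(=O)(OC)C(=[N+]=[N-])C(C)=O
Why: Seyferth–Gilbert homologation with the Ohira–Bestmann reagent on the open hydroxy-aldehyde tautomer of the lactol: the aldehyde carbon (C5) becomes an alkyne carbon and the former ring oxygen is released as the only free hydroxyl (O8), while the tert-butyl ester resists methoxide and the acetonide shields the aldol unit.

Step 7
Reactants: 9 alkynol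
Product: 10 8-O-(2-naphthylmethyl) ether of 9
Conditions: 2-naphthylmethyl 2,2,2-trichloroacetimidate, TfOH (cat.), CH2Cl2, 0 °C
Reagents that add atoms: 2-naphthylmethyl 2,2,2-trichloroacetimidate, ClC(Cl)(Cl)C(=N)OCc1ccc2ccccc2c1
Why: Acid-catalysed O-alkylation with a trichloroacetimidate, run without base so that the silyl group cannot migrate from O9 to O8; O8 is the only hydroxyl.

Step 8
Reactants: 10 NAP ether
Product: 12 methyl alkyne (C15–C4≡C5), via lithium acetylide 11 (not isolated)
Conditions: n-BuLi (1.05 equiv), THF, −78 °C; MeI, DMPU, −78 to 0 °C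
Reagents that add atoms: iodomethane, CI
Why: Alkyne deprotonation–alkylation: proton transfer from the terminal alkyne to n-BuLi is much faster at −78 °C than addition to the hindered tert-butyl ester (α-branched, next to a quaternary carbon), and the acetylide is then methylated on carbon.

Step 9
Reactants: 12 methyl alkyne
Product: 13 γ-lactone (O6–C12) with free tertiary 7-OH, 8-ONAP, 9-OTBDPS and C5≡C4–CH3
Conditions: CF3CO2H/CH2Cl2 (1:4), H2O (5 equiv), 0 °C to rt
Reagents that add atoms: none
Why: Acidic acetal hydrolysis and tert-butyl ester cleavage followed by 5-exo lactonisation: once the acetonide is gone O6 is the only hydroxyl that can reach C12 in a five-membered ring (O8 and O9 are blocked, O7 would give a β-lactone), and the NAP and TBDPS ethers tolerate the acid.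

Step 10
Reactants: 13 hydroxy lactone
Product: 14 lactone diol (7-OH, 9-OH)
Conditions: Bu4NF, AcOH (1:1), THF, rt
Reagents that add atoms: none
Why: Fluoride-mediated cleavage of the primary silyl ether, with acetic acid buffering so that the β-hydroxy lactone neither opens by retro-aldol reaction nor shifts its acyl group to O9.

Step 11
Reactants: 14 lactone diol
Product: 15 7,9-bis(triethylsilyl) ether
Conditions: Et3SiOTf, 2,6-lutidine, CH2Cl2, −78 to 0 °C
Reagents that add atoms: triethylsilyl trifluoromethanesulfonate, CC[Si](CC)(CC)OS(=O)(=O)C(F)(F)F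
Why: Silylation with a silyl triflate, reactive enough for the tertiary 7-OH; the primary 9-OTES is a temporary mask that step 13 converts into the aldehyde.

Step 12
Reactants: 15 bis-TES ether
Product: 17 (E)-alkenyl iodide (C5H=C4(CH3)I, iodine trans to C6), via alkenylzirconocene chloride 16 (not isolated)
Conditions: Cp2Zr(H)Cl (2.5 equiv), THF, rt to 40 °C; then I2, 0 °C
Reagents that add atoms: iodine, II
Why: Hydrozirconation–iodination: Zr–H adds syn across the alkyne and, with excess reagent, zirconium equilibrates to C4 next to the methyl group and away from the crowded C6/C7 region, which also keeps it from β-eliminating the allylic lactone oxygen; iodinolysis of the C–Zr bond with retention gives the E iodide.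

Step 13
Reactants: 17 (E)-alkenyl iodide
Product: 18 C9 aldehyde
Conditions: (COCl)2, DMSO, CH2Cl2, −78 to −40 °C; Et3N, −78 °C to rt
Reagents that add atoms: none
Why: Swern oxidation applied directly to a primary triethylsilyl ether: chlorodimethylsulfonium chloride exchanges the unhindered primary O–Si bond for an alkoxysulfonium ion, which Et3N collapses to the aldehyde, while the hindered tertiary TES ether is left alone.

Step 14
Reactants: 19 but-2-yn-1-ol
Product: 21 (Z)-3-iodobut-2-en-1-ol, via sodium alkenylalanate 20 (not isolated)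
Conditions: NaAlH2(OCH2CH2OCH3)2, THF, 0 °C to rt; then I2, −78 °C
Reagents that add atoms: iodine, II
Why: Alkoxide-directed trans-hydroalumination of a propargylic alcohol: hydride goes to C2 and aluminium ends on C3 inside a five-membered alanate, cis to the CH2O group, and iodinolysis with retention gives the Z iodide.

Step 15
Reactants: 21 (Z)-3-iodobut-2-en-1-ol
Product: 22 (Z)-3-iodobut-2-enal
Conditions: MnO2, CH2Cl2, rt, dark
Reagents that add atoms: none
Why: Allylic alcohol oxidation on MnO2 under neutral conditions, which keeps the Z geometry of the β-iodo enal.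

Step 16
Reactants: 22 (Z)-3-iodobut-2-enal
Product: 23 (3Z)-4-iodopenta-1,3-diene (kept as a cold ethereal solution)
Conditions: Ph3PCH3Br, KN(SiMe3)2, Et2O, −78 to 0 °C
Reagents that add atoms: methyltriphenylphosphonium bromide, C[P+](c1ccccc1)(c1ccccc1)c1ccccc1.[Br-]
Why: Wittig methylenation: the non-stabilised ylide adds to the aldehyde carbonyl much faster than to the β-iodo position, and the trisubstituted Z alkene is not involved.

Step 17
Reactants: 18 C9 aldehyde; 23 (3Z)-4-iodopenta-1,3-diene
Product: 25 C9 alcohol carrying the complete Z diene (8,9-anti), via (E)-penta-2,4-dien-2-yllithium 24 (not isolated)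
Conditions: 23, t-BuLi (2 equiv per 23), Et2O, −78 °C; then 18, THF, −78 °C; AcOH
Reagents that add atoms: none
Why: Iodine–lithium exchange with retention of alkene geometry, then 1,2-addition to the aldehyde under Felkin–Anh control: with a non-chelating lithium reagent the C8–O bond lies anti to the incoming nucleophile, which passes the C8 hydrogen and not the quaternary C7, so the new 9-OH should be anti (erythro) to O8 as in the target; at −78 °C the aldehyde reacts well before the lactone or the alkenyl iodide.

Step 18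
Reactants: 25 C9 alcohol
Product: 26 coupling precursor: α-methyl γ-lactone with E alkenyl iodide at C4, Z diene C10=C1–C2=C3, 7-OTES, 8-ONAP, 9-OTBS
Conditions: t-BuMe2SiOTf, 2,6-lutidine, CH2Cl2, −78 to 0 °C
Reagents that add atoms: tert-butyldimethylsilyl trifluoromethanesulfonate, CC(C)(C)[Si](C)(C)OS(=O)(=O)C(F)(F)F
Why: Silyl ether formation with a silyl triflate at the hindered allylic 9-OH; the TBS ether is chosen to survive the basic coupling, the enolate chemistry and DDQ.

Step 19
Reactants: 26 coupling precursor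
Product: 28 macrocycle (protected 11,13-dihydro core: ten-membered ring trans-fused to the α-methyl γ-lactone; 1(10)Z,4E; 7-OTES, 8-ONAP, 9-OTBS), via B-alkyl-9-BBN borane 27 (not isolated)
Conditions: 9-BBN, THF, 0 °C to rt; H2O; then slow addition to PdCl2(dppf) (cat.), AsPh3, Cs2CO3, DMF/THF/H2O, 50 °C, about 1 mM final concentration
Reagents that add atoms: none
Why: 9-BBN adds its B–H bond to the terminal C2=C3 alkene of the diene with boron on C3 (the trisubstituted C10=C1 alkene, the iodoalkene and the lactone do not react with this bulky borane); zerovalent palladium, formed from PdCl2(dppf), then inserts into the C4–I bond with retention, the hydroxyborate made with Cs2CO3/H2O hands the C3 alkyl group to palladium, and reductive elimination joins C3 to C4. This is an intramolecular B-alkyl Suzuki–Miyaura coupling, a known macrocyclisation that is used here near the lower limit of its ring size. The ten-membered carbocycle closes by reductive elimination from an eleven-membered palladacycle, a ring closure between an sp3 and an sp2 carbon in which both ring alkenes already have their geometry. No stereocentre is created. The step needs terminal-selective hydroboration (given by the size of 9-BBN), an unchanged E geometry at C4 (oxidative addition and reductive elimination at sp2 carbon are stereoretentive, and the C–I bond reacts far faster than the hindered allylic C6–O bond could ionise), reductive elimination ahead of β-hydride loss from the C3 alkyl palladium (wide bite angle of dppf), and cyclisation ahead of oligomerisation (slow addition to about 1 mM; the trans-fused lactone already fixes C5 and C8 on opposite faces as in the product, so only the two arms have to meet).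

Step 20
Reactants: 28 macrocycle
Product: 30 11-phenylselenyl lactone, via lactone lithium enolate 29 (not isolated)
Conditions: LiN(iPr)2, THF, −78 °C; PhSeBr, −78 °C
Reagents that add atoms: benzeneselenenyl bromide, Br[Se]c1ccccc1
Why: Enolate selenenylation: C11–H is the only acidic proton, the β-silyloxy enolate is stable at −78 °C, and the selenium electrophile is taken up at C11 (either face serves).

Step 21
Reactants: 30 11-phenylselenyl lactone
Product: 32 α-methylene lactone, via selenoxide 31 (not isolated)
Conditions: NaIO4, THF/MeOH/H2O, 0 °C to rt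
Reagents that add atoms: none
Why: Selenoxide syn-elimination: the only β-hydrogens are on the C13 methyl group because C7 is quaternary, so the alkene can only form exocyclic, and periodate oxidises selenium without epoxidising the ring alkenes.

Step 22
Reactants: 32 α-methylene lactone
Product: 33 C8 alcohol (7-OTES, 9-OTBS)
Conditions: DDQ, CH2Cl2/pH 7 phosphate buffer, rt
Reagents that add atoms: none
Why: Oxidative cleavage of the arylmethyl ether: DDQ abstracts hydride from the naphthylmethyl position and water releases the alcohol, with buffering to protect the silyl ethers and the acid-sensitive cyclodecadiene.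

Step 23
Reactants: 34 tiglic acid
Product: 35 (E)-2-methylbut-2-en-1-ol
Conditions: LiAlH4, Et2O, 0 °C
Reagents that add atoms: none
Why: Hydride reduction of the carboxylic acid to the primary allylic alcohol, the trisubstituted E alkene being untouched.

Step 24
Reactants: 35 (E)-2-methylbut-2-en-1-ol
Product: 36 (2R,3R)-2,3-epoxy-2-methylbutan-1-ol
Conditions: Ti(OiPr)4 (cat.), D-(−)-diethyl tartrate (cat.), t-BuOOH, 4 Å molecular sieves, CH2Cl2, −20 °C
Reagents that add atoms: tert-butyl hydroperoxide, CC(C)(C)OO
Why: Sharpless asymmetric epoxidation: the titanium tartrate complex delivers oxygen to one face of the allylic alcohol, and since L-(+)-tartrate gives (2S,3S) epoxy alcohols from E allylic alcohols, D-(−)-tartrate should set both epoxide centres as (2R,3R).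

Step 25
Reactants: 36 (2R,3R)-epoxy alcohol
Product: 37 (2S,3R)-2,3-dimethyloxirane-2-carboxylic acid
Conditions: TEMPO (cat.), PhI(OAc)2, MeCN/H2O, rt
Reagents that add atoms: water, O
Why: Oxoammonium-mediated oxidation of the primary alcohol through the aldehyde hydrate to the acid; the epoxide centres are not touched (the C2 label changes to S only because CO2H outranks the ring carbon).

Step 26
Reactants: 33 C8 alcohol; 37 (2S,3R)-epoxy acid
Product: 39 O8 epoxy ester (7-OTES, 9-OTBS), via mixed anhydride 38 (not isolated)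
Conditions: 37, 2,4,6-trichlorobenzoyl chloride, Et3N, THF, rt; then 33, DMAP (cat.), PhMe, rt to 40 °C
Reagents that add atoms: none
Why: Yamaguchi esterification: DMAP attacks the mixed anhydride at the epoxy acyl carbon and the acylpyridinium acylates O8, the only free hydroxyl; the acid has no α-hydrogen, so its stereocentres cannot epimerise.

Step 27
Reactants: 39 O8 epoxy ester
Product: 40 target CNP0420662.1
Conditions: HF·pyridine, pyridine, THF, 0 °C to rt
Reagents that add atoms: none
Why: Fluoride-mediated desilylation under buffered, mildly acidic conditions should remove the tertiary TES and the allylic TBS ether without acyl migration from O8, conjugate addition to the methylene lactone or transannular cyclisation of the diene.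

**Compound list**
1 | D-arabinose | O=C[C@@H](O)[C@H](O)[C@H](O)CO | starting material
2 | 5-O-(tert-butyldiphenylsilyl)-D-arabinofuranose, anomer mixture | OC1O[C@H](CO[Si](c2ccccc2)(c2ccccc2)C(C)(C)C)[C@@H](O)[C@@H]1O | intermediate
3 | 5-O-TBDPS-1,2-O-isopropylidene-β-D-arabinofuranose | CC1(C)O[C@@H]2O[C@H](CO[Si](c3ccccc3)(c3ccccc3)C(C)(C)C)[C@@H](O)[C@@H]2O1 | intermediate
4 | 5-O-TBDPS-1,2-O-isopropylidene-β-D-threo-pentofuranos-3-ulose | CC1(C)O[C@@H]2O[C@H](CO[Si](c3ccccc3)(c3ccccc3)C(C)(C)C)C(=O)[C@@H]2O1 | intermediate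
5 | tert-butyl propionate | CCC(=O)OC(C)(C)C | starting material
6 | lithium enolate of tert-butyl propionate | CC=C(O[Li])OC(C)(C)C | intermediate
7 | tert-butyl 2-[5-O-TBDPS-1,2-O-isopropylidene-β-D-lyxofuranos-3-C-yl]propanoate (3-OH β, C-branch α; C11 epimers) | CC1(C)O[C@@H]2O[C@H](CO[Si](c3ccccc3)(c3ccccc3)C(C)(C)C)[C@@](O)(C(C)C(=O)OC(C)(C)C)[C@@H]2O1 | intermediate
8 | tert-butyl 2-[5-O-TBDPS-2,3-O-isopropylidene-D-lyxofuranos-3-C-yl]propanoate (lactol, anomer mixture) | OC1O[C@H](CO[Si](c2ccccc2)(c2ccccc2)C(C)(C)C)[C@]2(C(C)C(=O)OC(C)(C)C)OC(C)(C)O[C@H]12 | intermediate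
9 | alkynol: terminal C4≡C5 alkyne, O6/O7 acetonide, 8-OH, 9-OTBDPS, C7–CH(CH3)CO2tBu (C6, C7, C8 as in the target) | C#C[C@H]1OC(C)(C)O[C@@]1(C(C)C(=O)OC(C)(C)C)[C@H](O)CO[Si](c2ccccc2)(c2ccccc2)C(C)(C)C | intermediate
10 | 8-O-NAP ether of 9 | C#C[C@H]1OC(C)(C)O[C@@]1(C(C)C(=O)OC(C)(C)C)[C@H](OCc2ccc3ccccc3c2)CO[Si](c2ccccc2)(c2ccccc2)C(C)(C)C | intermediate
11 | lithium acetylide of 10 | [Li]C#C[C@H]1OC(C)(C)O[C@@]1(C(C)C(=O)OC(C)(C)C)[C@H](OCc2ccc3ccccc3c2)CO[Si](c2ccccc2)(c2ccccc2)C(C)(C)C | intermediate
12 | methyl alkyne (CH3–C4≡C5), O6/O7 acetonide, 8-ONAP, 9-OTBDPS, tert-butyl ester | CC#C[C@H]1OC(C)(C)O[C@@]1(C(C)C(=O)OC(C)(C)C)[C@H](OCc2ccc3ccccc3c2)CO[Si](c2ccccc2)(c2ccccc2)C(C)(C)C | intermediate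
13 | α-methyl γ-lactone (O6–C12) with 6-(prop-1-ynyl), 7-OH, 8-ONAP, 9-OTBDPS | CC#C[C@H]1OC(=O)C(C)[C@]1(O)[C@H](OCc2ccc3ccccc3c2)CO[Si](c2ccccc2)(c2ccccc2)C(C)(C)C | intermediate
14 | lactone diol (7-OH, 9-OH), 8-ONAP | CC#C[C@H]1OC(=O)C(C)[C@]1(O)[C@H](OCc2ccc3ccccc3c2)CO | intermediate
15 | 7,9-bis(triethylsilyl) ether of 14 | CC#C[C@H]1OC(=O)C(C)[C@]1(O[Si](CC)(CC)CC)[C@H](OCc2ccc3ccccc3c2)CO[Si](CC)(CC)CC | intermediate
16 | alkenylzirconocene chloride (Zr on C4, trans to C6) | C/C(=C\[C@H]1OC(=O)C(C)[C@]1(O[Si](CC)(CC)CC)[C@H](OCc2ccc3ccccc3c2)CO[Si](CC)(CC)CC)[Zr](Cl)(C2C=CC=C2)C2C=CC=C2 | intermediate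
17 | (E)-alkenyl iodide C5H=C4(CH3)I, 7-OTES, 8-ONAP, 9-OTES | C/C(I)=C\[C@H]1OC(=O)C(C)[C@]1(O[Si](CC)(CC)CC)[C@H](OCc2ccc3ccccc3c2)CO[Si](CC)(CC)CC | intermediate
18 | C9 aldehyde with E iodide, 7-OTES, 8-ONAP | C/C(I)=C\[C@H]1OC(=O)C(C)[C@]1(O[Si](CC)(CC)CC)[C@H](OCc2ccc3ccccc3c2)C=O | intermediate
19 | but-2-yn-1-ol | CC#CCO | starting material
20 | sodium alkenylalanate (five-membered oxa-alumina ring) | CC1=CCO[Al-]1(OCCOC)OCCOC.[Na+] | intermediate
21 | (Z)-3-iodobut-2-en-1-ol | C/C(I)=C/CO | intermediate
22 | (Z)-3-iodobut-2-enal | C/C(I)=C/C=O | intermediate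
23 | (3Z)-4-iodopenta-1,3-diene | C=C/C=C(/C)I | intermediate
24 | (E)-penta-2,4-dien-2-yllithium | C=C/C=C(/C)[Li] | intermediate
25 | C9 alcohol with Z diene and E iodide (C6–C9 as in the target), 7-OTES, 8-ONAP | C/C(I)=C\[C@H]1OC(=O)C(C)[C@]1(O[Si](CC)(CC)CC)[C@H](OCc2ccc3ccccc3c2)[C@H](O)/C(C)=C\C=C | intermediate
26 | coupling precursor: 9-OTBS ether of 25 | C/C(I)=C\[C@H]1OC(=O)C(C)[C@]1(O[Si](CC)(CC)CC)[C@H](OCc2ccc3ccccc3c2)[C@H](O[Si](C)(C)C(C)(C)C)/C(C)=C\C=C | intermediate
27 | B-alkyl-9-BBN borane (boron on C3) | C/C(I)=C\[C@H]1OC(=O)C(C)[C@]1(O[Si](CC)(CC)CC)[C@H](OCc2ccc3ccccc3c2)[C@H](O[Si](C)(C)C(C)(C)C)/C(C)=C\CCB2C3CCCC2CCC3 | intermediate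
28 | macrocycle: protected 11,13-dihydro core (1(10)Z,4E; 7-OTES, 8-ONAP, 9-OTBS; C11 epimers) | CC1C(=O)O[C@@H]2/C=C(\C)CC/C=C(/C)[C@@H](O[Si](C)(C)C(C)(C)C)[C@@H](OCc3ccc4ccccc4c3)[C@@]12O[Si](CC)(CC)CC | intermediate
29 | lactone lithium enolate of 28 | CC1=C(O[Li])O[C@@H]2/C=C(\C)CC/C=C(/C)[C@@H](O[Si](C)(C)C(C)(C)C)[C@@H](OCc3ccc4ccccc4c3)[C@@]12O[Si](CC)(CC)CC | intermediate
30 | 11-phenylselenyl lactone | CC1([Se]c5ccccc5)C(=O)O[C@@H]2/C=C(\C)CC/C=C(/C)[C@@H](O[Si](C)(C)C(C)(C)C)[C@@H](OCc3ccc4ccccc4c3)[C@@]12O[Si](CC)(CC)CC | intermediate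
31 | selenoxide of 30 | CC1([Se](=O)c5ccccc5)C(=O)O[C@@H]2/C=C(\C)CC/C=C(/C)[C@@H](O[Si](C)(C)C(C)(C)C)[C@@H](OCc3ccc4ccccc4c3)[C@@]12O[Si](CC)(CC)CC | intermediate
32 | α-methylene lactone, 7-OTES, 8-ONAP, 9-OTBS | C=C1C(=O)O[C@@H]2/C=C(\C)CC/C=C(/C)[C@@H](O[Si](C)(C)C(C)(C)C)[C@@H](OCc3ccc4ccccc4c3)[C@@]12O[Si](CC)(CC)CC | intermediate
33 | C8 alcohol, 7-OTES, 9-OTBS | C=C1C(=O)O[C@@H]2/C=C(\C)CC/C=C(/C)[C@@H](O[Si](C)(C)C(C)(C)C)[C@@H](O)[C@@]12O[Si](CC)(CC)CC | intermediate
34 | tiglic acid | C/C=C(\C)C(O)=O | starting material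
35 | (E)-2-methylbut-2-en-1-ol | C/C=C(\C)CO | intermediate
36 | (2R,3R)-2,3-epoxy-2-methylbutan-1-ol | OC[C@@]1(C)O[C@@H]1C | intermediate
37 | (2S,3R)-2,3-dimethyloxirane-2-carboxylic acid | OC(=O)[C@@]1(C)O[C@@H]1C | intermediate
38 | mixed anhydride of 37 with 2,4,6-trichlorobenzoic acid | O=C(OC(=O)[C@@]1(C)O[C@@H]1C)c1c(Cl)cc(Cl)cc1Cl | intermediate
39 | O8 (2S,3R)-epoxy ester, 7-OTES, 9-OTBS | C=C1C(=O)O[C@@H]2/C=C(\C)CC/C=C(/C)[C@@H](O[Si](C)(C)C(C)(C)C)[C@@H](OC(=O)[C@@]3(C)O[C@@H]3C)[C@@]12O[Si](CC)(CC)CC | intermediate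
40 | CNP0420662.1: (6R,7R,8R,9R,1(10)Z,4E)-7,9-dihydroxy-8-[(2S,3R)-2,3-dimethyloxirane-2-carbonyloxy]germacra-1(10),4,11(13)-trien-12,6-olide | C=C1C(=O)O[C@@H]2/C=C(\C)CC/C=C(/C)[C@@H](O)[C@@H](OC(=O)[C@@]3(C)O[C@@H]3C)[C@@]12O | target

**Count**
Total steps: 27. Longest linear sequence: 21 steps (steps 1–13, 17–22, 26, 27); steps 14–16 and 23–25 make the two side fragments.

**Steps most likely to fail**

Step 19. The strained ten-membered ring may close more slowly than the alkylborane oligomerises, loses boron by protonolysis, or the alkylpalladium loses β-hydride. The fallback closes the ring at C9–C10 instead and sets out from iodide 17 and iododiene 23. Diene 23 is lithiated (t-BuLi) and silylated (Me3SiCl) to (3Z)-4-(trimethylsilyl)penta-1,3-diene F1. 9-BBN adds to its terminal alkene to give the alkylborane F2, which is coupled intermolecularly with 17 (PdCl2(dppf), AsPh3, Cs2CO3) to the open-chain C3–C4 coupled vinylsilane F3. N-Iodosuccinimide replaces silicon by iodine with retention to give the Z alkenyl iodide F4. Swern oxidation of the primary TES ether gives the aldehyde F5. CrCl2 with catalytic NiCl2 (DMSO/THF, high dilution) closes the ring by Nozaki–Hiyama–Kishi addition to the macrocyclic 9-alcohol F6, in which the C9 configuration then depends on the conformation of the closing ring. Silylation with t-BuMe2SiOTf brings the route back at 28.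

Step 17. Facial selectivity at C9 may be poor, because the O7 and O8 substituents are syn and their 1,2- and 1,3-induction need not reinforce; the organolithium may also attack the lactone. The fallback sets out from aldehyde 18. The addition is run as before without relying on its selectivity, and the mixture of 25 and its C9 epimer F7 is oxidised with Dess–Martin periodinane to the dienone F8. Zn(BH4)2 (Et2O, −30 °C) then reduces the ketone under chelation by the O8 ether oxygen, so that hydride arrives anti to C7 and gives the 8,9-anti alcohol, returning to 25.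

Step 26. Acylation of O8 may be too slow, since it sits between the quaternary C7 silyl ether and the C9 silyl ether, so that the mixed anhydride decomposes or DMAP opens the epoxide first. The fallback sets out from 33. The tertiary TES ether is removed first (HF·pyridine buffered with pyridine, 0 °C) to give the 7,8-diol F9. The now less crowded secondary O8 is acylated with 37 by the same mixed-anhydride method, in preference to the tertiary O7, to give the hydroxy ester F10. HF·pyridine then removes the TBS ether, and the route comes back at 40.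

**Further compounds**
F1 | step 19 | (3Z)-4-(trimethylsilyl)penta-1,3-diene | C=C/C=C(/C)[Si](C)(C)C
F2 | step 19 | B-alkyl-9-BBN borane from F1 | C/C(=C/CCB1C2CCCC1CCC2)[Si](C)(C)C
F3 | step 19 | open-chain C3–C4 coupled product with Z vinylsilane at C10, 7-OTES, 8-ONAP, 9-OTES | C/C(CC/C=C(/C)[Si](C)(C)C)=C\[C@H]1OC(=O)C(C)[C@]1(O[Si](CC)(CC)CC)[C@H](OCc2ccc3ccccc3c2)CO[Si](CC)(CC)CC
F4 | step 19 | Z alkenyl iodide at C10 from F3 | C/C(CC/C=C(/C)I)=C\[C@H]1OC(=O)C(C)[C@]1(O[Si](CC)(CC)CC)[C@H](OCc2ccc3ccccc3c2)CO[Si](CC)(CC)CC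
F5 | step 19 | C9 aldehyde with Z alkenyl iodide at C10 | C/C(CC/C=C(/C)I)=C\[C@H]1OC(=O)C(C)[C@]1(O[Si](CC)(CC)CC)[C@H](OCc2ccc3ccccc3c2)C=O
F6 | step 19 | macrocyclic 9-alcohol, 7-OTES, 8-ONAP | CC1C(=O)O[C@@H]2/C=C(\C)CC/C=C(/C)[C@@H](O)[C@@H](OCc3ccc4ccccc4c3)[C@@]12O[Si](CC)(CC)CC
F7 | step 17 | C9 epimer of 25 | C/C(I)=C\[C@H]1OC(=O)C(C)[C@]1(O[Si](CC)(CC)CC)[C@H](OCc2ccc3ccccc3c2)[C@@H](O)/C(C)=C\C=C
F8 | step 17 | C9 dienone | C/C(I)=C\[C@H]1OC(=O)C(C)[C@]1(O[Si](CC)(CC)CC)[C@H](OCc2ccc3ccccc3c2)C(=O)/C(C)=C\C=C
F9 | step 26 | 7,8-diol, 9-OTBS | C=C1C(=O)O[C@@H]2/C=C(\C)CC/C=C(/C)[C@@H](O[Si](C)(C)C(C)(C)C)[C@@H](O)[C@@]12O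
F10 | step 26 | O8 epoxy ester with free 7-OH, 9-OTBS | C=C1C(=O)O[C@@H]2/C=C(\C)CC/C=C(/C)[C@@H](O[Si](C)(C)C(C)(C)C)[C@@H](OC(=O)[C@@]3(C)O[C@@H]3C)[C@@]12O
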